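All runs were generated by integration with constants of no real substance; scatter was added.

Target is what you want from alder and cedar, and the nucleophile, the limiting reagent at 0.950 equiv, caps it. Here is the quick number you asked for.

| setting | theta | zeta | alder | cedar |
|---|---|---|---|---|
| electrophile | 0.020 M | 0.020 M | 0.020 M | 0.020 M |
| nucleophile | 0.95 equiv | 0.95 equiv | 0.950 equiv | 0.950 equiv |
| free base | 1.4 equiv | 1.3 equiv | 1.20 equiv | 1.60 equiv |
| scavenger | 1 equiv | 1 equiv | 1.00 equiv | 1.00 equiv |
| remark | run made earlier | run made earlier |  |  |
| time |  |  | 5.0 d | 5.0 d |

- theta (time / d: electrophile / %, target / %): 1.04: 27.5, 72.5; 2.08: 15.9, 83.5; 3.00: 11.3, 88.9; 4.00: 8.9, 91.3; 5.00: 8.0, 91.9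
- zeta (time / d: electrophile / %, target / %): 0.417: 48.6, 50.6; 0.833: 31.7, 68.3; 1.25: 22.9, 76.6; 2.50: 13.6, 87.1; 5.00: 10.1, 90.8

(scatter of a reading: 1 percentage point)

- part of the electrophile that has reacted at the end, alder
- part of the electrophile that has reacted at the end, cedar
- what raising the equivalents of free base from its lowest to its highest value here does to the part of the electrophile that has reacted (changes below 5 percentage points count as none) (no change / it rises / it falls)

- a species is counted by the electrophile in it: one homo dimer counts as two
- amounts and yields of acid set free count idle adduct too
- steps that have been proposed: electrophile + acid set free <-> idle adduct; acid set free + scavenger -> scavenged by-product; 2 electrophile -> homo dimer; acid set free + free base <-> salt of the base; nucleophile + acid set free <-> protonated nucleophile; electrophile + nucleophile -> acid set free + target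

In the theta run, electrophile and target sum to the charge within the scatter, so we reckon with the step electrophile + nucleophile and take nucleophile left as electrophile left minus the excess of electrophile. For that step, ln([electrophile]/[nucleophile]) climbs in proportion to time. From the first reading of each run we read κ, the rate constant times the starting concentration, as 2.87 /d in theta and 2.75 /d in zeta, alike at the two charges of free base for single readings with a scatter of 1 percentage point, and we carry theta's value. The decades of separation, the powers of ten by which that ratio has moved since the start, are excess times κ times time, over 2.30: for alder 0.312. That is less than one decade, so alder is still moving at 5.0 d, and our reckoning gives 90.7% reacted. Free base does not enter it, and alder's 1.20 equiv is more than the 0.950 equiv of acid the nucleophile can set free, so our number serves cedar too.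

Your forecast says 91% for alder, 91.5% for cedar and no change, reasoning that “the acid stays mopped up”. Unlike ours, it separates the two flasks slightly.

The flask gives 92.2% for alder, 92.3% for cedar and no change, a change of 0.049 points.

    electrophile + acid set free ⇌ idle adduct, settled at all times (K = 98.0 /M)
    acid set free + scavenger → scavenged by-product (k = 0.140 /M/s)
    2 electrophile → homo dimer (k = 6.10 × 10⁻⁶ /M/s)
    acid set free + free base ⇌ salt of the base (K = 39000 /M, k = 0.0220 /M/s)
    nucleophile + acid set free ⇌ protonated nucleophile, settled at all times (K = 6600 /M)
    electrophile + nucleophile → acid set free + target (k = 0.00230 /M/s)

Alder's end state shows 0.336 decades against our 0.312. In alder, electrophile + nucleophile uses electrophile 180 times faster than the homo dimer step just after the start, and 110 times faster at 0.324 d. At the end, target stands at 91.5% and homo dimer at 0.731%. For the forecast to fail, alder's answer moves by 5 points at 0.878 equiv or 1.06 equiv of nucleophile, or at 2.61 d.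

On a neighbour flask, alder with 0.240 equiv of nucleophile, the same κ gives 4.74 decades, more than one, so we expect target near that charge. The computed flask has 0% of its nucleophile left, target 24.0% and 29.9% of the electrophile reacted.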